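- A small charge started my reckoning: 16 mM of impurity stood in Wednesday's run, Friday's run and the new flask alike, against catalyst charges from 30.0 mM to 120 mM.

| flask | left-handed substrate | right-handed substrate | partner | free catalyst | impurity | remark | time |
|---|---|---|---|---|---|---|---|
| Wednesday's | 0.30 M | 0.30 M | 1.1 equiv | 10 mol% | 16 mM | run made earlier |  |
| Friday's | 0.30 M | 0.30 M | 1.1 equiv | 40 mol% | 16 mM | run made earlier |  |
| flask | 0.30 M | 0.30 M | 1.10 equiv | 20 mol% | 16 mM |  | 40 h |

| run | time / h | left-handed substrate / % | right-handed substrate / % |
|---|---|---|---|
| Wednesday's | 2.50 | 48.4 | 49.5 |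
| Wednesday's | 8.00 | 47.7 | 49.1 |
| Wednesday's | 15.0 | 46.8 | 48.6 |
| Wednesday's | 20.0 | 46.9 | 48.5 |
| Wednesday's | 30.0 | 46.5 | 47.8 |
| Wednesday's | 40.0 | 47.2 | 48.6 |
| Wednesday's | 50.0 | 45.7 | 47.9 |
| Friday's | 4.00 | 40.5 | 45.1 |
| Friday's | 6.00 | 37.5 | 45.5 |
| Friday's | 8.00 | 37.2 | 43.6 |
| Friday's | 15.0 | 35.1 | 43.3 |
| Friday's | 20.0 | 36.4 | 42.6 |
| Friday's | 30.0 | 35.7 | 42.9 |
| Friday's | 50.0 | 36.0 | 43.5 |

(standard deviation of a reading: 0.5 percentage points)

- free catalyst is single-handed; left-handed substrate and right-handed substrate are mirror images of each other, charged as a racemate, each of them at the stated concentration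
- the numbers in the tables scatter by 0.5 percentage points (one standard deviation)
- an excess is the difference of the two amounts in percent of their sum
- an excess is below zero if the other one leads

* part of the left-handed substrate and right-handed substrate charged together that has reacted at 40 h
* excess of left-handed product over right-handed product in the product at 40 h
* excess of right-handed substrate over left-handed substrate among what is left of the two at 40 h

- I first took the catalysed step by itself, with one partner used per turn and the catalyst returned. Partner then limits c at 55.0%, yet Wednesday's readings were flat from 15.0 h at c = 5.10% and Friday's from 15.0 h at 21.1%.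
- So I supposed that partner also leaves by a catalyst-free path. Let f be the share of partner reaching product, which was 9.27% on Wednesday and 38.4% on Friday, and let o = f/(1 − f) be its odds, 0.102 and 0.624.
- I expected the odds to grow in step with catalyst. With the charged catalyst, the even-odds catalyst came out as 294 mM on Wednesday and 192 mM on Friday, a poor match. Their mean gives the new flask c = 10.9%.
- Then I let the impurity take catalyst one for one, leaving working catalyst W. This gave 14.0 mM on Wednesday and 104 mM on Friday. I defined K = W/o, the working catalyst that gives even odds between product and loss of partner.
- K read 137 mM on Wednesday and 167 mM on Friday, and Friday's substrate readings ended lower. I replaced both by their mean, 152 mM.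
- The new flask has W = 44.0 mM, so o = 0.290 and c = 12.4%. Using either reading of K instead moves c between 11.5% and 13.4%, and that is the error of taking the mean.
- The forecast, holding that “the final conversion is essentially proportional to loading”, gave c = 10.6%, eP = 35.5% and eS = 4.2%, a lower c than my 12.4%.
- The simulation gave c = 12.3%, eP = 35.1% and eS = 4.93%.

    partner → decomposed reagent (k = 0.00247 min⁻¹)
    partner + free catalyst + right-handed substrate → free catalyst + right-handed product (k = 0.0211 M⁻² min⁻¹)
    free catalyst + impurity → spent catalyst (k = 4.66 M⁻¹ min⁻¹)
    partner + free catalyst + left-handed substrate → free catalyst + left-handed product (k = 0.0461 M⁻² min⁻¹)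
    2 partner → self-condensation product (k = 0.00127 M⁻¹ min⁻¹)

- In the new flask, partner was the limiting reagent: 0.033% of its charge stood at 40.0 h, against 83% of the left-handed substrate. W/K put the odds of its reaching product at 0.290. With the depletion of partner taken away, the same flask gave c = 66.0% instead of 12.3% and eP = 21.1% instead of 35.1%, so that depletion is a part of why it stopped early and of why eP stood at the higher value.
- In the neighbour flask with 34 mol% of free catalyst, W = 86.0 mM, so K gives odds of 0.566 and c = 19.9%. The simulation gave 19.2%.

(The earlier runs and the new flask were generated by integration with made-up constants, and the scatter is random.)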